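**Retrosynthetic overview**

1. Target 31 ⇐ late epoxidation of the 3Z alkene, 9‑O‑angeloylation, acetonide removal, C1 oxidation and lactone α‑methylenation of macrocyclic alcohol 24.
2. 24 ⇐ intramolecular Nozaki–Hiyama–Kishi closure of the C1–C10 bond in the seco vinyl iodide/aldehyde 23; this forms the ten‑membered carbocycle.
3. 23 ⇐ decarboxylative radical conjugate addition (C7–C8 bond) joining butenolide aldehyde 11 (C1–C7, C11, C12) with dioxolane acid 19 (C8–C10, C14).
4. 11 ⇐ 3‑methylanisole (Birch reduction/ozonolysis fixes the Z trisubstituted alkene) + methyl propiolate; 19 ⇐ D‑tartaric acid; the angelate comes from mixed anhydride 22, made separately.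
5. Ring order: γ‑lactone (as butenolide, step 6) → ten‑membered ring (step 17) → epoxide (step 22).

Convention used below (target locants): C1 = ring ketone, C3/C4 = epoxide carbons (CH3 on C4), C6 = lactone O–CH, C7 = ring‑fusion CH, C8 = CHOH, C9 = CH–O‑angelate, C10 = C(=CH2), C11/C12 = lactone α‑carbon/carbonyl; the target is (3S,4R,6R,7R,8R,9R) with a 6,7‑trans lactone and a cis (Z‑derived) epoxide.

**Route**

Step 1
Reactants: 1 3-methylanisole
Product: 2 1-methoxy-5-methylcyclohexa-1,4-diene
Conditions: Li, liq. NH3/THF, t-BuOH, −78 to −33 °C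
Reagents that add atoms: none
Why: Birch reduction gives the unconjugated dihydroanisole in which the future C3=C4 alkene lies inside a six-membered ring and is therefore Z.

Step 2
Reactants: 2 1-methoxy-5-methylcyclohexa-1,4-diene
Product: 4 methyl (3Z)-3-methyl-6-oxohex-3-enoate, via methoxy hydroperoxide 3 (not isolated)
Conditions: O3 (1.0 equiv), CH2Cl2/MeOH, −78 °C; then Me2S, −78 °C to rt
Reagents that add atoms: ozone [O-][O+]=O
Why: Chemoselective ozonolysis (Criegee mechanism) cleaves only the electron-rich enol-ether alkene, opening the ring to an ester (C6) and an aldehyde (C1) with the Z alkene untouched.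

Step 3
Reactants: 4 methyl (3Z)-3-methyl-6-oxohex-3-enoate
Product: 5 methyl (3Z)-6,6-dimethoxy-3-methylhex-3-enoate
Conditions: HC(OMe)3, TsOH (cat.), MeOH, 0 °C to rt
Reagents that add atoms: trimethyl orthoformate COC(OC)OC
Why: Acid-catalysed acetalization masks the C1 aldehyde so that the two chain ends stay differentiated.

Step 4
Reactants: 5 methyl (3Z)-6,6-dimethoxy-3-methylhex-3-enoate
Product: 6 (3Z)-6,6-dimethoxy-3-methylhex-3-enal
Conditions: iBu2AlH (1.05 equiv), CH2Cl2, −78 °C; aq. KNaC4H4O6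
Reagents that add atoms: none
Why: Partial ester reduction stops at the aldehyde because the tetrahedral aluminate is stable at −78 °C and collapses only on work-up.

Step 5
Reactants: 6 (3Z)-6,6-dimethoxy-3-methylhex-3-enal; 7 methyl propiolate
Product: 8 methyl (4R,6Z)-4-hydroxy-9,9-dimethoxy-6-methylnon-6-en-2-ynoate
Conditions: (S,S)-ProPhenol (20 mol %), Me2Zn (3 equiv), Ph3PO (40 mol %), toluene, 4 °C
Reagents that add atoms: none
Why: Zinc–ProPhenol catalysed asymmetric alkynylation adds the zinc alkynylide to one aldehyde face and sets C6 as the 4R carbinol (the ligand antipode is taken if Mosher analysis shows the opposite sense).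

Step 6
Reactants: 8 methyl (4R,6Z)-4-hydroxy-9,9-dimethoxy-6-methylnon-6-en-2-ynoate
Product: 10 (5R)-5-[(2Z)-5,5-dimethoxy-2-methylpent-2-en-1-yl]furan-2(5H)-one, via Z-enoate 9 (not isolated)
Conditions: H2 (1 atm), Pd/CaCO3 poisoned with Pb(OAc)2, quinoline, EtOAc, rt; then PPTS (cat.), CH2Cl2, rt
Reagents that add atoms: none
Why: Lindlar cis-semihydrogenation gives the Z-enoate, whose γ-hydroxyl lactonizes to the butenolide without touching C6.

Step 7
Reactants: 10 (5R)-5-[(2Z)-5,5-dimethoxy-2-methylpent-2-en-1-yl]furan-2(5H)-one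
Product: 11 (3Z)-4-methyl-5-[(2R)-5-oxo-2,5-dihydrofuran-2-yl]pent-3-enal
Conditions: PPTS (10 mol %), acetone/H2O (10:1), 45 °C
Reagents that add atoms: water O
Why: Mild acid-catalysed acetal hydrolysis (transacetalization to acetone) frees the C1 aldehyde before any acid-labile ketal is in the molecule.

Step 8
Reactants: 12 D-(−)-tartaric acid
Product: 13 dimethyl (4S,5S)-2,2-dimethyl-1,3-dioxolane-4,5-dicarboxylate
Conditions: 2,2-dimethoxypropane, MeOH, TsOH (cat.), 50 °C; cyclohexane azeotrope
Reagents that add atoms: 2,2-dimethoxypropane COC(C)(C)OC; methanol CO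
Why: One-pot Fischer esterification and ketalization protects the threo diol as the trans dioxolane without touching either stereocentre.

Step 9
Reactants: 13 dimethyl (4S,5S)-2,2-dimethyl-1,3-dioxolane-4,5-dicarboxylate
Product: 14 methyl (4S,5R)-5-(hydroxymethyl)-2,2-dimethyl-1,3-dioxolane-4-carboxylate
Conditions: NaBH4 (0.6 equiv), MeOH, 0 °C
Reagents that add atoms: none
Why: Borohydride reduces one activated α-alkoxy ester of the C2-symmetric diester, and the mono-alcohol is separated from diol and recovered diester.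

Step 10
Reactants: 14 methyl (4S,5R)-5-(hydroxymethyl)-2,2-dimethyl-1,3-dioxolane-4-carboxylate
Product: 15 methyl (4S,5S)-5-formyl-2,2-dimethyl-1,3-dioxolane-4-carboxylate
Conditions: Dess–Martin periodinane, CH2Cl2, 0 °C to rt
Reagents that add atoms: none
Why: Dess–Martin oxidation gives the aldehyde under neutral conditions, and the trans arrangement on the dioxolane is the thermodynamic one.

Step 11
Reactants: 15 methyl (4S,5S)-5-formyl-2,2-dimethyl-1,3-dioxolane-4-carboxylate
Product: 16 methyl (4S,5R)-5-ethynyl-2,2-dimethyl-1,3-dioxolane-4-carboxylate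
Conditions: dimethyl (1-diazo-2-oxopropyl)phosphonate, K2CO3, MeOH, 0 °C to rt
Reagents that add atoms: Ohira–Bestmann reagent COP(=O)(OC)C(=[N+]=[N-])C(C)=O
Why: Seyferth–Gilbert homologation in its Ohira–Bestmann form converts the aldehyde into the terminal alkyne (C10≡C14) under mild carbonate conditions.

Step 12
Reactants: 16 methyl (4S,5R)-5-ethynyl-2,2-dimethyl-1,3-dioxolane-4-carboxylate
Product: 17 methyl (4S,5S)-2,2-dimethyl-5-[1-(tributylstannyl)ethenyl]-1,3-dioxolane-4-carboxylate
Conditions: Bu3SnH (1.5 equiv), Mo(CO)3(CNtBu)3 (2 mol %), hydroquinone, THF, 55 °C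
Reagents that add atoms: tributyltin hydride CCCC[SnH](CCCC)CCCC
Why: Molybdenum-catalysed hydrostannation of a propargylic ether places tin on the internal carbon next to the oxygenated centre.

Step 13
Reactants: 17 methyl (4S,5S)-2,2-dimethyl-5-[1-(tributylstannyl)ethenyl]-1,3-dioxolane-4-carboxylate
Product: 18 methyl (4S,5S)-5-(1-iodoethenyl)-2,2-dimethyl-1,3-dioxolane-4-carboxylate
Conditions: I2, CH2Cl2, 0 °C
Reagents that add atoms: iodine II
Why: Iododestannylation is an ipso substitution that turns the alkenylstannane into the 2-iodoalkene needed for the ring closure.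

Step 14
Reactants: 18 methyl (4S,5S)-5-(1-iodoethenyl)-2,2-dimethyl-1,3-dioxolane-4-carboxylate
Product: 19 (4S,5S)-5-(1-iodoethenyl)-2,2-dimethyl-1,3-dioxolane-4-carboxylic acid
Conditions: LiOH, THF/H2O, 0 °C; then 1 M HCl to pH 3
Reagents that add atoms: lithium hydroxide [Li+].[OH-]
Why: Saponification frees the acid that serves as radical precursor, and any epimerization at its α-carbon is harmless because that centre is destroyed and reset in step 16.

Step 15
Reactants: 20 angelic acid; 21 2,4,6-trichlorobenzoyl chloride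
Product: 22 (2Z)-2-methylbut-2-enoic 2,4,6-trichlorobenzoic anhydride
Conditions: Et3N, toluene, rt; filtered and used as a toluene solution
Reagents that add atoms: none
Why: Acyl substitution gives the Yamaguchi mixed anhydride, and without a nucleophilic catalyst the Z geometry of the angeloyl group is kept.

Step 16
Reactants: 11 (3Z)-4-methyl-5-[(2R)-5-oxo-2,5-dihydrofuran-2-yl]pent-3-enal; 19 (4S,5S)-5-(1-iodoethenyl)-2,2-dimethyl-1,3-dioxolane-4-carboxylic acid
Product: 23 (3Z)-5-{(2R,3S)-3-[(4R,5S)-5-(1-iodoethenyl)-2,2-dimethyl-1,3-dioxolan-4-yl]-5-oxooxolan-2-yl}-4-methylpent-3-enal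
Conditions: Ir[dF(CF3)ppy]2(dtbbpy)PF6 (2 mol %), K2HPO4, DMF, blue LEDs, rt
Reagents that add atoms: none
Why: In this photoredox decarboxylative Giese addition the dioxolan-4-yl radical attacks the butenolide β-carbon anti to the C6 side chain (6,7-trans) and through its own face anti to the iodovinyl group (8,9-trans), so C7 and C8 are each set by the neighbouring resident centre.

Step 17
Reactants: 23 seco vinyl iodide aldehyde
Product: 24 macrocyclic allylic alcohol (ten-membered ring closed at C1–C10; 1-OH as both epimers; 6R,7S,8R,9R)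
Conditions: CrCl2 (10 equiv), NiCl2 (1 mol % of CrCl2), DMSO/THF, 0.003 M, syringe-pump addition, rt
Reagents that add atoms: none
Why: In this intramolecular Nozaki–Hiyama–Kishi reaction the alkenylchromium species formed at C10 adds chemoselectively to the C1 aldehyde under high dilution, and the C1 configuration is irrelevant because it is oxidised in step 19.

Step 18
Reactants: 24 macrocyclic allylic alcohol
Product: 27 α-methylene lactone alcohol (11-methylidene; 1-OH epimers; 6R,7S,8R,9R), via Mannich base 25 (not isolated), via ammonium iodide 26 (not isolated)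
Conditions: LiN(iPr)2 (2.5 equiv), THF, −78 °C; CH2=NMe2+ I−, −78 to 0 °C; then MeI, CH2Cl2/MeOH, rt; then aq. NaHCO3, EtOAc
Reagents that add atoms: dimethylmethylideneammonium iodide (Eschenmoser's salt) C=[N+](C)C.[I-]; iodomethane CI (its methyl is carried only by 26 and leaves as trimethylamine)
Why: A lactone-enolate Mannich reaction followed by exhaustive N-methylation and Hofmann-type β-elimination installs the exocyclic methylene, the extra base only parking the C1 hydroxyl as its alkoxide.

Step 19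
Reactants: 27 α-methylene lactone alcohol
Product: 28 macrocyclic enone (1-oxo; 10-methylidene; 8,9-acetonide; 6R,7S,8R,9R)
Conditions: Dess–Martin periodinane, CH2Cl2, 0 °C
Reagents that add atoms: none
Why: Dess–Martin oxidation converts both allylic alcohol epimers into the enone under neutral conditions, so the 3Z alkene does not move into conjugation.

Step 20
Reactants: 28 macrocyclic enone
Product: 29 8,9-diol (6R,7R,8R,9R)
Conditions: AcOH/H2O (4:1), 40 °C
Reagents that add atoms: none
Why: Acid-catalysed hydrolysis of the strained trans-fused isopropylidene ketal frees the diol, while lactone, enone and alkene are inert to dilute acetic acid.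

Step 21
Reactants: 29 8,9-diol; 22 (2Z)-2-methylbut-2-enoic 2,4,6-trichlorobenzoic anhydride
Product: 30 9-O-angelate (8-OH free; 6R,7R,8R,9R)
Conditions: Et3N (2 equiv), toluene, 40 °C
Reagents that add atoms: none
Why: Yamaguchi-type acylation without nucleophilic catalyst keeps the angelate geometry, and the allylic 9-OH next to the sp2 carbon C10 is expected to react before the 8-OH that sits beside the ring-fusion carbon C7.

Step 22
Reactants: 30 9-O-angelate
Product: 31 target CNP0348992.7 (3S,4R,6R,7R,8R,9R)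
Conditions: mCPBA (1.1 equiv), NaHCO3, CH2Cl2, 0 °C
Reagents that add atoms: mCPBA OOC(=O)c1cccc(Cl)c1
Why: Prilezhaev epoxidation picks the only electron-rich alkene over the three conjugated ones and is expected to attack the outward-facing π-face of the ten-membered ring, giving the cis 3S,4R epoxide.

**Compound list**

1 | 3-methylanisole | COc1cccc(C)c1 | starting material
2 | 1-methoxy-5-methylcyclohexa-1,4-diene | COC1=CCC=C(C)C1 | intermediate
3 | methyl (3Z)-6-hydroperoxy-6-methoxy-3-methylhex-3-enoate | COC(=O)C/C(C)=C\CC(OC)OO | intermediate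
4 | methyl (3Z)-3-methyl-6-oxohex-3-enoate | COC(=O)C/C(C)=C\CC=O | intermediate
5 | methyl (3Z)-6,6-dimethoxy-3-methylhex-3-enoate | COC(=O)C/C(C)=C\CC(OC)OC | intermediate
6 | (3Z)-6,6-dimethoxy-3-methylhex-3-enal | O=CC/C(C)=C\CC(OC)OC | intermediate
7 | methyl propiolate | C#CC(=O)OC | starting material
8 | methyl (4R,6Z)-4-hydroxy-9,9-dimethoxy-6-methylnon-6-en-2-ynoate | COC(=O)C#C[C@H](O)C/C(C)=C\CC(OC)OC | intermediate
9 | methyl (2Z,4R,6Z)-4-hydroxy-9,9-dimethoxy-6-methylnona-2,6-dienoate | COC(=O)/C=C\[C@H](O)C/C(C)=C\CC(OC)OC | intermediate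
10 | (5R)-5-[(2Z)-5,5-dimethoxy-2-methylpent-2-en-1-yl]furan-2(5H)-one | O=C1C=C[C@@H](C/C(C)=C\CC(OC)OC)O1 | intermediate
11 | (3Z)-4-methyl-5-[(2R)-5-oxo-2,5-dihydrofuran-2-yl]pent-3-enal | O=C1C=C[C@@H](C/C(C)=C\CC=O)O1 | intermediate
12 | D-(−)-tartaric acid, (2S,3S) | OC(=O)[C@@H](O)[C@H](O)C(=O)O | starting material
13 | dimethyl (4S,5S)-2,2-dimethyl-1,3-dioxolane-4,5-dicarboxylate | COC(=O)[C@H]1OC(C)(C)O[C@@H]1C(=O)OC | intermediate
14 | methyl (4S,5R)-5-(hydroxymethyl)-2,2-dimethyl-1,3-dioxolane-4-carboxylate | COC(=O)[C@H]1OC(C)(C)O[C@@H]1CO | intermediate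
15 | methyl (4S,5S)-5-formyl-2,2-dimethyl-1,3-dioxolane-4-carboxylate | COC(=O)[C@H]1OC(C)(C)O[C@@H]1C=O | intermediate
16 | methyl (4S,5R)-5-ethynyl-2,2-dimethyl-1,3-dioxolane-4-carboxylate | COC(=O)[C@H]1OC(C)(C)O[C@@H]1C#C | intermediate
17 | methyl (4S,5S)-2,2-dimethyl-5-[1-(tributylstannyl)ethenyl]-1,3-dioxolane-4-carboxylate | COC(=O)[C@H]1OC(C)(C)O[C@@H]1C(=C)[Sn](CCCC)(CCCC)CCCC | intermediate
18 | methyl (4S,5S)-5-(1-iodoethenyl)-2,2-dimethyl-1,3-dioxolane-4-carboxylate | COC(=O)[C@H]1OC(C)(C)O[C@@H]1C(=C)I | intermediate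
19 | (4S,5S)-5-(1-iodoethenyl)-2,2-dimethyl-1,3-dioxolane-4-carboxylic acid | OC(=O)[C@H]1OC(C)(C)O[C@@H]1C(=C)I | intermediate
20 | angelic acid, (2Z)-2-methylbut-2-enoic acid | C/C=C(/C)C(=O)O | starting material
21 | 2,4,6-trichlorobenzoyl chloride | O=C(Cl)c1c(Cl)cc(Cl)cc1Cl | starting material
22 | (2Z)-2-methylbut-2-enoic 2,4,6-trichlorobenzoic anhydride | C/C=C(/C)C(=O)OC(=O)c1c(Cl)cc(Cl)cc1Cl | intermediate
23 | (3Z)-5-{(2R,3S)-3-[(4R,5S)-5-(1-iodoethenyl)-2,2-dimethyl-1,3-dioxolan-4-yl]-5-oxooxolan-2-yl}-4-methylpent-3-enal | O=C1O[C@H](C/C(C)=C\CC=O)[C@H](C1)[C@H]2OC(C)(C)O[C@@H]2C(=C)I | intermediate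
24 | macrocyclic allylic alcohol: ten-membered ring C1–C10, 1-OH (both epimers), 3Z alkene with 4-CH3, 10-methylidene, 8,9-trans acetonide, 6,7-trans-fused γ-lactone with C11H2; 6R,7S,8R,9R | C1C(=O)O[C@@H]2C/C(C)=C\CC(O)C(=C)[C@H]3OC(C)(C)O[C@@H]3[C@@H]12 | intermediate
25 | Mannich base: 24 with CH2NMe2 on C11 (C11 epimers) | CN(C)CC1C(=O)O[C@@H]2C/C(C)=C\CC(O)C(=C)[C@H]3OC(C)(C)O[C@@H]3[C@@H]12 | intermediate
26 | ammonium iodide: 24 with CH2NMe3+ I− on C11 | C[N+](C)(C)CC1C(=O)O[C@@H]2C/C(C)=C\CC(O)C(=C)[C@H]3OC(C)(C)O[C@@H]3[C@@H]12.[I-] | intermediate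
27 | α-methylene lactone alcohol: 24 with 11-methylidene; 6R,7S,8R,9R | C=C1C(=O)O[C@@H]2C/C(C)=C\CC(O)C(=C)[C@H]3OC(C)(C)O[C@@H]3[C@@H]12 | intermediate
28 | macrocyclic enone: 1-oxo, 10-methylidene, 11-methylidene, 8,9-acetonide, 3Z alkene; 6R,7S,8R,9R | C=C1C(=O)O[C@@H]2C/C(C)=C\CC(=O)C(=C)[C@H]3OC(C)(C)O[C@@H]3[C@@H]12 | intermediate
29 | 8,9-diol of 28; 6R,7R,8R,9R | C=C1C(=O)O[C@@H]2C/C(C)=C\CC(=O)C(=C)[C@@H](O)[C@H](O)[C@@H]12 | intermediate
30 | 9-O-angelate of 29 (3,4-deoxy target); 6R,7R,8R,9R | C=C1C(=O)O[C@@H]2C/C(C)=C\CC(=O)C(=C)[C@@H](OC(=O)/C(C)=C\C)[C@H](O)[C@@H]12 | intermediate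
31 | CNP0348992.7; 3S,4R,6R,7R,8R,9R | C=C1C(=O)O[C@@H]2C[C@@]3(C)O[C@H]3CC(=O)C(=C)[C@@H](OC(=O)/C(C)=C\C)[C@H](O)[C@@H]12 | target

**Step count and risks**

Total step count: 22. Longest linear sequence: 14 steps (steps 1–7 then 16–22; the tartrate branch, steps 8–14 then 16–22, is equally long; step 15 is a one-step side branch).

Most likely to fail, step 17 (ring closure). Closing a ten-membered ring that carries two trans-fused five-membered rings may give oligomers, and the β,γ-unsaturated aldehyde is sensitive. The fallback sets out from alkyne ester 16 (with butenolide aldehyde 11) and comes back at 24. Ester 16 is saponified with LiOH to (4S,5R)-5-ethynyl-2,2-dimethyl-1,3-dioxolane-4-carboxylic acid F1. The same photoredox decarboxylative addition to 11 gives the ynal (3Z)-5-{(2R,3S)-3-[(4R,5R)-5-ethynyl-2,2-dimethyl-1,3-dioxolan-4-yl]-5-oxooxolan-2-yl}-4-methylpent-3-enal F2. A nickel-catalysed reductive alkyne–aldehyde macrocyclization (Ni(cod)2, the bulky carbene 1,3-bis(2,6-diisopropylphenyl)imidazol-2-ylidene, Et3SiH, THF, high dilution) forms the C1–C10 bond at the internal alkyne carbon and gives the 1-O-triethylsilyl ether of 24 F3. Bu4NF/AcOH then returns 24; this path also avoids carrying a vinyl iodide through the radical step.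

Step 21 (regioselective angeloylation). The 8-OH may compete with or outrun the 9-OH, and the angelate can isomerize to tiglate if conditions are pushed. The fallback sets out from diol 29 and comes back at 30. It uses the kinetic bias in the opposite sense: TESCl/imidazole at −40 °C blocks the more reactive hydroxyl as the 8-O-triethylsilyl ether of 29 F4. Acylation of the remaining 9-OH with 22 gives the 8-O-triethylsilyl ether of 30 F5, and HF·pyridine in THF removes the silyl group to give 30.

Step 22 (face selectivity of the epoxidation). The peracid may attack the other face of the 3Z alkene and give the 3R,4S epoxide. The fallback sets out from 30 and comes back at 31. NBS in aqueous DME adds bromonium from the face the peracid prefers, and water opens it at the tertiary C4 from the opposite face to give the (3R,4R)-3-bromo-4-hydroxy bromohydrin F6. Ag2O in THF then closes the epoxide by inversion at C3, which places the oxygen on the face opposite to that reached by direct epoxidation and gives 31.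

**Further compounds**

F1 | step 17 | (4S,5R)-5-ethynyl-2,2-dimethyl-1,3-dioxolane-4-carboxylic acid | OC(=O)[C@H]1OC(C)(C)O[C@@H]1C#C
F2 | step 17 | (3Z)-5-{(2R,3S)-3-[(4R,5R)-5-ethynyl-2,2-dimethyl-1,3-dioxolan-4-yl]-5-oxooxolan-2-yl}-4-methylpent-3-enal | O=C1O[C@H](C/C(C)=C\CC=O)[C@H](C1)[C@H]2OC(C)(C)O[C@@H]2C#C
F3 | step 17 | 1-O-triethylsilyl ether of 24 | C1C(=O)O[C@@H]2C/C(C)=C\CC(O[Si](CC)(CC)CC)C(=C)[C@H]3OC(C)(C)O[C@@H]3[C@@H]12
F4 | step 21 | 8-O-triethylsilyl ether of 29 | C=C1C(=O)O[C@@H]2C/C(C)=C\CC(=O)C(=C)[C@@H](O)[C@H](O[Si](CC)(CC)CC)[C@@H]12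
F5 | step 21 | 8-O-triethylsilyl ether of 30 | C=C1C(=O)O[C@@H]2C/C(C)=C\CC(=O)C(=C)[C@@H](OC(=O)/C(C)=C\C)[C@H](O[Si](CC)(CC)CC)[C@@H]12
F6 | step 22 | (3R,4R)-3-bromo-4-hydroxy bromohydrin of 30 | C=C1C(=O)O[C@@H]2C[C@@](C)(O)[C@H](Br)CC(=O)C(=C)[C@@H](OC(=O)/C(C)=C\C)[C@H](O)[C@@H]12
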